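Handing over a proton is the easy step here: the acidic substrate gives one to the free base and becomes an anion, which the readings do not show. Monday's target and acidic substrate add up to 90.2% of the charge at 0.250 d but 98.3% at 0.417 d, so something unread stood between them and then became target.

| setting | Monday's | Tuesday's | flask |
|---|---|---|---|
| acidic substrate | 0.20 M | 0.20 M | 0.20 M |
| free base | 0.40 equiv | 1.6 equiv | 0.800 equiv |
| electrophile | 1.05 equiv (in portions, 2) | 1.05 equiv (in portions, 2) | 1.05 equiv (in portions, 2) |
| remark | run made earlier; portions every 3.0 h | run made earlier; portions every 3.0 h | the portions of electrophile follow each other after 3.0 h, the first at the start |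
| time |  |  | 4.0 d |

- Monday's (time / d: target / %, acidic substrate / %): 0.250: 16.3, 73.9; 0.417: 23.9, 74.4; 0.625: 24.0, 72.3; 0.833: 26.1, 73.7; 1.25: 26.6, 71.4; 2.00: 28.7, 69.3; 3.00: 30.8, 67.3
- Tuesday's (time / d: target / %, acidic substrate / %): 0.250: 32.0, 47.8; 0.417: 42.0, 48.7; 0.625: 46.0, 49.1; 0.833: 49.4, 47.3; 1.25: 54.5, 45.1; 2.00: 59.5, 38.1; 3.00: 63.4, 33.2

(each reading ± 1 percentage point)

- a reading or a percentage of target counts all its forms, free or not

* amount of target in percent of the acidic substrate charged, at 10 h, 30 h, 2.5 d and 4.0 d

This reckoning takes the electrophile to turn the anion into target, with the proton staying behind as protonated base. Each percent of target T therefore keeps one percent of the base occupied. In this flask the free base, at 0.800 equiv, is charged below the electrophile at 1.05 equiv and below the one equivalent of acidic substrate, so it is the limiting reagent. This reckoning gives C = 80.0%, the ceiling C being the free-base charge in percent of the acidic substrate charged. The room R = C − T is the base not tied to target. Monday's ceiling is 40.0%, and Tuesday, with 1.6 equiv of free base, reads 63.4% at 3.00 d, above it. The ceiling is a bound and gives no course.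

The forecast gives 33.5%, 41%, 46.5% and 51% at the asked times, on the ground that “Burst size scales as the square root of the base charge”. Its last value stays under the ceiling, with R = 29 percentage points.

    electrophile + anion → target (k = 3.00 × 10⁻⁴ M⁻¹ s⁻¹)
    crystals ⇌ target, rate k2*(cs2 - [target]) while solid is left; crystals form when [target] > cs2 (solubility = 24.0 mM, k = 5.40 × 10⁻⁴ s⁻¹)
    acidic substrate + free base ⇌ protonated base + anion, settled at all times (K = 2.10)
    free base ⇌ dormant form (K = 35.0, k = 1.30 × 10⁻⁴ s⁻¹)

The flask gives 31.9%, 40.6%, 46.5% and 51.5%, crystals counted in, so the forecast stands within its margin. At 4.00 d the flask holds 0.0538 M of dormant form, which is 26.9% of the acidic substrate charged. The room of 29 points under the ceiling of 80.0% is this dormant form, with the protonated base paired with 1.01% of anion and 0.535% of free base on the same scale. Monday's run, under its ceiling of 40.0%, reads 30.8% at 3.00 d, a room of 9.2 points.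

(Readings and results stem from a simulated flask on assumed constants.)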